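**Strategy**

Ring B is disconnected at C9=C10, the enol-ether double bond of the ring-B diosphenol, as an aldol condensation. The quaternary C5 of ring A is flanked by C4 and C10, so both can be the carbonyls of achiral 2-methylcyclohexane-1,3-dione. An L-phenylalanine-mediated Robinson annulation with a PMB-oxymethyl vinyl ketone closes ring B at C9–C10 by choosing one of two enantiotopic ketones: it fixes C5 and brings in the C9 oxygen in one operation. The precursor is a σ-symmetric triketone formed in the same flask. The surviving C4 ketone becomes a C3=C4 olefin whose hydroboration, steered by the angular methyl, sets C3 and C4. Isopropylidenation, esterification with a separately built (Z,Z)-acid and PMB removal complete the route.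

Key step: step 3

Remark: eremophilane numbering is used in the text (ring A = C1–C5, C10; ring B = C5–C10; C14 = CH3 on C5, C15 = CH3 on C4, C11 = isopropylidene carbon); the target is (3R,4R,5R) with Z geometry in both enoate units, as its SMILES encodes.

**Route**

Step 1
Reactants: 1 2-chloro-N-methoxy-N-methylacetamide; 2 4-methoxybenzyl alcohol
Product: 3 N-methoxy-N-methyl-2-[(4-methoxybenzyl)oxy]acetamide
Conditions: NaH, Bu4NI (cat.), THF, 0 °C → rt
Reagents that add atoms: none
Why: Williamson etherification, in which the sodium alkoxide of 2 displaces the activated α-chloride (SN2) much faster than it attacks the N-methoxy-N-methylamide carbonyl.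

Step 2
Reactants: 3 N-methoxy-N-methyl-2-[(4-methoxybenzyl)oxy]acetamide
Product: 4 1-[(4-methoxybenzyl)oxy]but-3-en-2-one
Conditions: CH2=CHMgBr, THF, −78 → 0 °C; inverse quench into cold 1 M HCl
Reagents that add atoms: vinylmagnesium bromide, C=C[Mg]Br
Why: Weinreb ketone synthesis, in which the chelated tetrahedral magnesium intermediate survives until the acidic inverse quench, which prevents over-addition and protonates the released amine before it can add to the enone.

Step 3
Reactants: 4 1-[(4-methoxybenzyl)oxy]but-3-en-2-one; 5 2-methylcyclohexane-1,3-dione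
Product: 8 (S)-5-[(4-methoxybenzyl)oxy]-8a-methyl-3,4,8,8a-tetrahydronaphthalene-1,6(2H,7H)-dione, via triketone 6 (not isolated), via cis-ketol 7 (not isolated)
Conditions: Et3N (5 mol %), DMF, rt; then L-phenylalanine (1.0 equiv), (1S)-(+)-CSA (0.5 equiv), 30 → 65 °C
Reagents that add atoms: none
Why: Triethylamine-catalysed Michael addition of dione 5 to enone 4 gives the σ-symmetric triketone 6; L-phenylalanine then forms the enamine of the side-chain ketone towards the PMB-oxy-bearing C9, which adds to one of the two enantiotopic ring carbonyls (future C10) in an acid-assisted, hydrogen-bonded chair transition state, and the cis-ketol 7 loses water to the tetrasubstituted C9=C10 enol-ether enone. The closest known reaction is the Hajos–Parrish–Eder–Sauer–Wiechert annulation in its phenylalanine/CSA variant for α-substituted side-chain ketones (asymmetric Robinson annulation to Wieland–Miescher ketones). Ring B closes in a 6-(enolendo)-exo-trig aldol mode followed by E1cB dehydration. The only stereocentre that survives, quaternary C5, is set by the amino acid, whose carboxylic acid activates the carbonyl syn to it and should select the same enantiotopic group as in the L-amino-acid route to (S)-Wieland–Miescher ketone. The step needs enantiotopic-group selectivity, which is catalyst-controlled, and C9 rather than C7 enamine regiochemistry, which the substrate secures because a C7 enamine could only close a four-membered ring and reverts.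

Step 4
Reactants: 8 (S)-5-[(4-methoxybenzyl)oxy]-8a-methyl-3,4,8,8a-tetrahydronaphthalene-1,6(2H,7H)-dione
Product: 9 (R)-1-[(4-methoxybenzyl)oxy]-4a-methyl-5-methylidene-4,4a,5,6,7,8-hexahydronaphthalen-2(3H)-one
Conditions: Ph3PCH3Br, KOt-Bu, toluene, 0 °C → rt
Reagents that add atoms: methyltriphenylphosphonium bromide, C[P+](c1ccccc1)(c1ccccc1)c1ccccc1.[Br-]
Why: Wittig methylenation should occur at the saturated C4 ketone because the cross-conjugated, α-alkoxy-substituted C8 carbonyl is much less electrophilic and is partly masked as its enolate under the basic conditions, as in chemoselective olefination of the Wieland–Miescher ketone.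

Step 5
Reactants: 9 (R)-1-[(4-methoxybenzyl)oxy]-4a-methyl-5-methylidene-4,4a,5,6,7,8-hexahydronaphthalen-2(3H)-one
Product: 10 (R)-1-[(4-methoxybenzyl)oxy]-4a,5-dimethyl-4,4a,7,8-tetrahydronaphthalen-2(3H)-one
Conditions: Co(salen-tBu4)Cl (3 mol %), PhSiH3 (6 mol %), benzene, rt
Reagents that add atoms: none
Why: Cobalt-hydride hydrogen-atom-transfer isomerisation moves the 1,1-disubstituted exocyclic olefin to the more stable trisubstituted C3=C4 position (C3 is the only allylic carbon bearing hydrogen) through a tertiary radical, so no cationic 1,2-shift of the angular methyl can intervene.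

Step 6
Reactants: 10 (R)-1-[(4-methoxybenzyl)oxy]-4a,5-dimethyl-4,4a,7,8-tetrahydronaphthalen-2(3H)-one
Product: 11 (4aR,5R,6R)-1-[(4-methoxybenzyl)oxy]-4a,5-dimethyl-2,3,4,4a,5,6,7,8-octahydronaphthalene-2,6-diol (mixture of C2 epimers, i.e. at eremophilane C8)
Conditions: BH3·THF (3 equiv), THF, 0 °C → rt; then NaOH, H2O2, 0 °C
Reagents that add atoms: hydrogen peroxide, OO
Why: Hydroboration–oxidation adds H and OH syn and anti-Markovnikov (B to C3) from the face opposite the pseudoaxial C5 methyl, as for Δ5-steroids, which sets C3 (OH trans to C15) and C4 (C15 cis to C14) together, while the C8 ketone is reduced as well and is restored in step 7.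

Step 7
Reactants: 11 (4aR,5R,6R)-1-[(4-methoxybenzyl)oxy]-4a,5-dimethyl-2,3,4,4a,5,6,7,8-octahydronaphthalene-2,6-diol
Product: 12 (4aR,5R,6R)-6-hydroxy-1-[(4-methoxybenzyl)oxy]-4a,5-dimethyl-4,4a,5,6,7,8-hexahydronaphthalen-2(3H)-one
Conditions: MnO2, CH2Cl2, rt
Reagents that add atoms: none
Why: Manganese dioxide oxidises only the allylic C8 alcohol back to the enone and leaves the saturated secondary C3 alcohol untouched.

Step 8
Reactants: 12 (4aR,5R,6R)-6-hydroxy-1-[(4-methoxybenzyl)oxy]-4a,5-dimethyl-4,4a,5,6,7,8-hexahydronaphthalen-2(3H)-one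
Product: 13 (4aR,5R,6R)-6-hydroxy-3-(2-hydroxypropan-2-yl)-1-[(4-methoxybenzyl)oxy]-4a,5-dimethyl-4,4a,5,6,7,8-hexahydronaphthalen-2(3H)-one (mixture of C3 epimers, i.e. at eremophilane C7)
Conditions: LDA (2.5 equiv), THF, −78 °C; ZnCl2; acetone, −78 → −40 °C; AcOH quench
Reagents that add atoms: acetone, CC(C)=O
Why: Aldol addition in which LDA forms the C3 alkoxide and the kinetic cross-conjugated C7 (α′) enolate, whose zinc aldolate with acetone resists retro-aldol cleavage; the C7 configuration is irrelevant because it is removed in step 15.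

Step 9
Reactants: 14 angelic acid, (Z)-2-methylbut-2-enoic acid; 15 2-bromoethanol
Product: 16 2-hydroxyethyl (Z)-2-methylbut-2-enoate
Conditions: Cs2CO3, DMF, 50 °C
Reagents that add atoms: none
Why: O-alkylation of caesium angelate (SN2) builds the ester without ever activating the acid, so the Z olefin cannot isomerise to the tiglate.

Step 10
Reactants: 16 2-hydroxyethyl (Z)-2-methylbut-2-enoate
Product: 17 2-oxoethyl (Z)-2-methylbut-2-enoate
Conditions: Dess–Martin periodinane, NaHCO3, CH2Cl2, 0 °C → rt
Reagents that add atoms: none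
Why: Dess–Martin oxidation of the primary alcohol under buffered, non-basic conditions should give the α-acyloxy aldehyde without enolisation or acyl loss.

Step 11
Reactants: 18 diphenyl phosphite; 19 tert-butyl 2-bromopropanoate (racemic)
Product: 20 tert-butyl 2-(diphenoxyphosphoryl)propanoate (racemic)
Conditions: Et3N, CH2Cl2, 0 °C → rt
Reagents that add atoms: none
Why: Michaelis–Becker-type P-alkylation of the H-phosphonate by the α-bromo ester, the standard entry to Ando diaryl phosphonate reagents.

Step 12
Reactants: 17 2-oxoethyl (Z)-2-methylbut-2-enoate; 20 tert-butyl 2-(diphenoxyphosphoryl)propanoate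
Product: 21 tert-butyl (Z)-2-methyl-4-{[(Z)-2-methylbut-2-enoyl]oxy}but-2-enoate
Conditions: NaH, THF, −78 → 0 °C
Reagents that add atoms: none
Why: Ando variant of the Horner–Wadsworth–Emmons reaction, in which the electron-poor diphenyl phosphonate eliminates from the kinetic syn oxaphosphetane faster than it equilibrates, giving the (Z)-trisubstituted enoate, and the γ-oxygen is already acylated so no butenolide can form.

Step 13
Reactants: 21 tert-butyl (Z)-2-methyl-4-{[(Z)-2-methylbut-2-enoyl]oxy}but-2-enoate
Product: 22 (Z)-2-methyl-4-{[(Z)-2-methylbut-2-enoyl]oxy}but-2-enoic acid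
Conditions: TFA, CH2Cl2, 0 °C → rt
Reagents that add atoms: none
Why: Acidolysis of the tert-butyl ester (E1 loss of isobutene) leaves the primary allylic angelate and both Z olefins untouched.

Step 14
Reactants: 13 aldol adduct (C3-OH free); 22 (Z)-2-methyl-4-{[(Z)-2-methylbut-2-enoyl]oxy}but-2-enoic acid
Product: 23 (3R,4R,5R)-9-[(4-methoxybenzyl)oxy]-7-(2-hydroxypropan-2-yl)-8-oxoeremophil-9-en-3-yl (Z)-2-methyl-4-{[(Z)-2-methylbut-2-enoyl]oxy}but-2-enoate (C7 epimers)
Conditions: 2,4,6-Cl3C6H2COCl, Et3N, toluene, rt; then 13, DMAP (0.2 equiv), 0 °C → rt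
Reagents that add atoms: none
Why: Yamaguchi esterification through the mixed 2,4,6-trichlorobenzoic anhydride acylates the secondary equatorial C3 hydroxyl and not the tertiary carbinol, and low DMAP loading at low temperature limits Z→E isomerisation.

Step 15
Reactants: 23 hydroxy ester
Product: 24 (3R,4R,5R)-9-[(4-methoxybenzyl)oxy]-8-oxoeremophila-7(11),9-dien-3-yl (Z)-2-methyl-4-{[(Z)-2-methylbut-2-enoyl]oxy}but-2-enoate
Conditions: MsCl, Et3N, CH2Cl2, 0 °C → rt
Reagents that add atoms: none
Why: Mesylation of the tertiary β-hydroxy ketone (via sulfene) is followed by E1cB elimination towards the acidic C7–H, giving the conjugated tetrasubstituted C7=C11 isopropylidene.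

Step 16
Reactants: 24 PMB-protected target
Product: 25 CNP0301409.1, (3R,4R,5R)-9-hydroxy-8-oxoeremophila-7(11),9-dien-3-yl (Z)-2-methyl-4-{[(Z)-2-methylbut-2-enoyl]oxy}but-2-enoate
Conditions: DDQ, CH2Cl2/pH 7 buffer, 0 °C
Reagents that add atoms: none
Why: Oxidative PMB cleavage (hydride abstraction by DDQ, then hydrolysis of the oxocarbenium ion) frees the hydrogen-bonded C9 enol under neutral conditions that should leave both unsaturated esters and the dienone intact.

**Compound list**

1 | 2-chloro-N-methoxy-N-methylacetamide | CON(C)C(=O)CCl | starting material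
2 | 4-methoxybenzyl alcohol | COc1ccc(CO)cc1 | starting material
3 | N-methoxy-N-methyl-2-[(4-methoxybenzyl)oxy]acetamide | CON(C)C(=O)COCc1ccc(OC)cc1 | intermediate
4 | 1-[(4-methoxybenzyl)oxy]but-3-en-2-one | C=CC(=O)COCc1ccc(OC)cc1 | intermediate
5 | 2-methylcyclohexane-1,3-dione | CC1C(=O)CCCC1=O | starting material
6 | 2-{4-[(4-methoxybenzyl)oxy]-3-oxobutyl}-2-methylcyclohexane-1,3-dione (achiral triketone) | CC1(CCC(=O)COCc2ccc(OC)cc2)C(=O)CCCC1=O | intermediate
7 | cis-fused ketol, 4a-hydroxy-5-[(4-methoxybenzyl)oxy]-8a-methyloctahydronaphthalene-1,6-dione (4a-OH cis to 8a-CH3, 8a as in 8, C5 not assigned) | C1CC[C@]2(O)C(OCc3ccc(OC)cc3)C(=O)CC[C@]2(C)C1=O | intermediate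
8 | (S)-5-[(4-methoxybenzyl)oxy]-8a-methyl-3,4,8,8a-tetrahydronaphthalene-1,6(2H,7H)-dione | C1CCC2=C(OCc3ccc(OC)cc3)C(=O)CC[C@]2(C)C1=O | intermediate
9 | (R)-1-[(4-methoxybenzyl)oxy]-4a-methyl-5-methylidene-4,4a,5,6,7,8-hexahydronaphthalen-2(3H)-one | C1CCC2=C(OCc3ccc(OC)cc3)C(=O)CC[C@]2(C)C1=C | intermediate
10 | (R)-1-[(4-methoxybenzyl)oxy]-4a,5-dimethyl-4,4a,7,8-tetrahydronaphthalen-2(3H)-one | C1=C(C)[C@@]2(C)CCC(=O)C(OCc3ccc(OC)cc3)=C2CC1 | intermediate
11 | (4aR,5R,6R)-1-[(4-methoxybenzyl)oxy]-4a,5-dimethyl-2,3,4,4a,5,6,7,8-octahydronaphthalene-2,6-diol (C2 epimers) | O[C@@H]1CCC2=C(OCc3ccc(OC)cc3)C(O)CC[C@]2(C)[C@H]1C | intermediate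
12 | (4aR,5R,6R)-6-hydroxy-1-[(4-methoxybenzyl)oxy]-4a,5-dimethyl-4,4a,5,6,7,8-hexahydronaphthalen-2(3H)-one | O[C@@H]1CCC2=C(OCc3ccc(OC)cc3)C(=O)CC[C@]2(C)[C@H]1C | intermediate
13 | (4aR,5R,6R)-6-hydroxy-3-(2-hydroxypropan-2-yl)-1-[(4-methoxybenzyl)oxy]-4a,5-dimethyl-4,4a,5,6,7,8-hexahydronaphthalen-2(3H)-one (C3 epimers) | O[C@@H]1CCC2=C(OCc3ccc(OC)cc3)C(=O)C(C(C)(C)O)C[C@]2(C)[C@H]1C | intermediate
14 | angelic acid, (Z)-2-methylbut-2-enoic acid | C/C=C(/C)C(=O)O | starting material
15 | 2-bromoethanol | OCCBr | starting material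
16 | 2-hydroxyethyl (Z)-2-methylbut-2-enoate | C/C=C(/C)C(=O)OCCO | intermediate
17 | 2-oxoethyl (Z)-2-methylbut-2-enoate | C/C=C(/C)C(=O)OCC=O | intermediate
18 | diphenyl phosphite | O=[PH](Oc1ccccc1)Oc1ccccc1 | starting material
19 | tert-butyl 2-bromopropanoate (racemic) | CC(Br)C(=O)OC(C)(C)C | starting material
20 | tert-butyl 2-(diphenoxyphosphoryl)propanoate (racemic) | CC(C(=O)OC(C)(C)C)P(=O)(Oc1ccccc1)Oc1ccccc1 | intermediate
21 | tert-butyl (Z)-2-methyl-4-{[(Z)-2-methylbut-2-enoyl]oxy}but-2-enoate | C/C=C(/C)C(=O)OC/C=C(/C)C(=O)OC(C)(C)C | intermediate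
22 | (Z)-2-methyl-4-{[(Z)-2-methylbut-2-enoyl]oxy}but-2-enoic acid | C/C=C(/C)C(=O)OC/C=C(/C)C(=O)O | intermediate
23 | (3R,4R,5R)-9-[(4-methoxybenzyl)oxy]-7-(2-hydroxypropan-2-yl)-8-oxoeremophil-9-en-3-yl ester of 22 (C7 epimers) | C/C=C(/C)C(=O)OC/C=C(/C)C(=O)O[C@@H]1CCC2=C(OCc3ccc(OC)cc3)C(=O)C(C(C)(C)O)C[C@]2(C)[C@H]1C | intermediate
24 | (3R,4R,5R)-9-[(4-methoxybenzyl)oxy]-8-oxoeremophila-7(11),9-dien-3-yl ester of 22 | C/C=C(/C)C(=O)OC/C=C(/C)C(=O)O[C@@H]1CCC2=C(OCc3ccc(OC)cc3)C(=O)C(=C(C)C)C[C@]2(C)[C@H]1C | intermediate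
25 | CNP0301409.1, (3R,4R,5R)-9-hydroxy-8-oxoeremophila-7(11),9-dien-3-yl (Z)-2-methyl-4-{[(Z)-2-methylbut-2-enoyl]oxy}but-2-enoate | C/C=C(/C)C(=O)OC/C=C(/C)C(=O)O[C@@H]1CCC2=C(O)C(=O)C(=C(C)C)C[C@]2(C)[C@H]1C | target

**Step count**

Total: 16 steps. Longest linear sequence: 11 steps (steps 1–8 and 14–16).

**Steps most likely to fail**

Step 3 (key step). Discrimination between the enantiotopic carbonyls may be incomplete and enamine formation on the alkoxy-bearing side may be slow, with partial loss of the PMB group under the acid co-catalyst. The fallback carries the C9 oxygen in after, not through, the ring closure. It sets out from 5: methyl vinyl ketone and L-proline (DMSO) give (S)-Wieland–Miescher ketone F1, the same C9–C10 closure on the parent substrate. Alkaline hydrogen peroxide then epoxidises the enone to the 9,10-epoxy ketone F2. Acid (H2SO4/AcOH) isomerises this to the diosphenol (S)-5-hydroxy-8a-methyl-3,4,8,8a-tetrahydronaphthalene-1,6(2H,7H)-dione F3, as in the steroid 4,5-epoxy-3-ketone to 4-hydroxy-enone conversion. O-Alkylation with 4-methoxybenzyl chloride and K2CO3 (DMF) gives 8, where the fallback rejoins the route.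

Step 6. Borane may be consumed by the enone carbonyl while attack on the hindered C3=C4 bond is slow, or the C9=C10 enol ether may be hydroborated once the carbonyl is reduced. The fallback sets C3 by epoxidation instead and avoids hydride reagents. It sets out from 10: mCPBA/NaHCO3 should epoxidise the electron-rich C3=C4 bond anti to the angular methyl to give the 3,4-epoxide F4. Diethylaluminium 2,2,6,6-tetramethylpiperidide (excess, toluene, 0 °C) should open it by abstraction of a C15 hydrogen to the allylic alcohol (3R,5R)-3-hydroxy-4-methylidene compound F5. Hydrogenation with Crabtree's catalyst from the hydroxyl-bearing face, which is also the face opposite the angular methyl, gives 12, where the fallback rejoins the route (compound 11 is bypassed).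

Step 14. The activated acid may isomerise Z→E through reversible conjugate addition of DMAP, and acylation of the hindered C3 hydroxyl may be sluggish. The fallback builds the Z olefin on the substrate so that no Z-acid is ever activated. It sets out from 13: EDC/DMAP acylation with 2-(diphenoxyphosphoryl)propanoic acid F6 (from 20 and TFA) gives the C3 phosphonopropanoate F7. An Ando olefination of F7 with aldehyde 17 under mild NaI/DBU conditions (THF, −78 → 0 °C, which leave the tertiary β-hydroxy ketone alone) gives 23, where the fallback rejoins the route.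

Further compounds
F1 | step 3 | (S)-Wieland–Miescher ketone, (S)-8a-methyl-3,4,8,8a-tetrahydronaphthalene-1,6(2H,7H)-dione | C[C@]12CCC(=O)C=C1CCCC2=O
F2 | step 3 | 4a,5-epoxide of F1 (angular methyl as in F1, epoxide face not assigned) | C1CCC2(O3)C3C(=O)CC[C@]2(C)C1=O
F3 | step 3 | (S)-5-hydroxy-8a-methyl-3,4,8,8a-tetrahydronaphthalene-1,6(2H,7H)-dione | C1CCC2=C(O)C(=O)CC[C@]2(C)C1=O
F4 | step 6 | 3,4-epoxide of 10, oxygen anti to the C5 methyl (eremophilane numbering) | O1[C@@H]2CCC3=C(OCc4ccc(OC)cc4)C(=O)CC[C@]3(C)[C@]12C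
F5 | step 6 | (4aR,6R)-6-hydroxy-1-[(4-methoxybenzyl)oxy]-4a-methyl-5-methylidene-4,4a,5,6,7,8-hexahydronaphthalen-2(3H)-one | O[C@@H]1CCC2=C(OCc3ccc(OC)cc3)C(=O)CC[C@]2(C)C1=C
F6 | step 14 | 2-(diphenoxyphosphoryl)propanoic acid (racemic) | CC(C(=O)O)P(=O)(Oc1ccccc1)Oc1ccccc1
F7 | step 14 | C3 2-(diphenoxyphosphoryl)propanoate of 13 | CC(C(=O)O[C@@H]1CCC2=C(OCc3ccc(OC)cc3)C(=O)C(C(C)(C)O)C[C@]2(C)[C@H]1C)P(=O)(Oc1ccccc1)Oc1ccccc1
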